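The numbers in the tables stem from a simulated flask on assumed constants.

**The count.** One mole of solid reagent charged can be priced in moles of left-handed substrate taken up, and the curve of the excess in this flask is reckoned here by that count.

the same everywhere: solid reagent 0.248 M
- green: left-handed substrate 0.15 M; right-handed substrate 0.15 M; precatalyst 3.1 mM; run made earlier
- ochre: left-handed substrate 0.23 M; right-handed substrate 0.23 M; precatalyst 3.1 mM; run made earlier
- teal: left-handed substrate 0.31 M; right-handed substrate 0.31 M; precatalyst 4.7 mM; run made earlier
- flask: left-handed substrate 0.31 M; right-handed substrate 0.31 M; precatalyst 3.1 mM; time 2.5 d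

- green (time / h: right-handed substrate / %, left-handed substrate / %): 3.00: 53, 45; 5.00: 51, 41; 8.00: 51, 29; 12.0: 49, 16; 20.0: 50, 6; 40.0: 47, 0
- ochre (time / h: right-handed substrate / %, left-handed substrate / %): 2.50: 49, 48; 8.00: 49, 32; 12.0: 50, 20; 20.0: 49, 9; 30.0: 49, 6; 40.0: 47, 8
- teal (time / h: right-handed substrate / %, left-handed substrate / %): 8.00: 48, 28; 15.0: 51, 17; 20.0: 51, 15; 30.0: 46, 17; 40.0: 52, 15

(standard deviation of a reading: 1.5 percentage points)

1. whether the excess of right-handed substrate over left-handed substrate among what is left of the two reaches 80% by 2.5 d (no / yes)
2. the highest excess of right-handed substrate over left-handed substrate among what is left of the two up to 2.5 d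

**Reading teal.** The green run, charged with less left-handed substrate than solid reagent, ends at 0% left-handed substrate. The teal run, charged with more, reads flat at a mean of 15.7% from 20.0 h on, while its right-handed substrate still reads 52% at the last point. So by these readings the teal run took up 0.213 M of left-handed substrate from 0.248 M of solid reagent, which gives 0.858 as the capture yield, the moles of left-handed substrate gone per mole of solid reagent charged once the curve is flat.

**The curve.** The charge of the flask differs from that of the teal run in its precatalyst, 3.1 mM against 4.7 mM, so the mean fall of the teal run up to 8.00 h, scaled by that ratio, gives a reckoned mean slope of 0.0112 M h⁻¹. The capture yield allows the flask 0.213 M of capture, which at that slope takes 18.9 h, shorter than the 2.5 d allowed, so the reckoned straight line meets its level inside the run. With right-handed substrate counted at its charge, the excess levels at 52.3%. On the same count an excess of 80% asks for left-handed substrate at 5.56% of the two charged, less than the reckoned level of 15.7%, so the reckoned excess stays below 80%.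

**Result.** The forecast answers no with a top of 47%, lower than the 52.3% reckoned here, on the words “The plateaus show that coupling partner runs out”. The flask gives no and a top of 53.9%.

    coupling partner + catalyst + left-handed substrate → catalyst + left-handed product (k = 660 L² mol⁻² h⁻¹)
    coupling partner + catalyst + right-handed substrate → catalyst + right-handed product (k = 7.40 L² mol⁻² h⁻¹)
    coupling partner + precatalyst → catalyst + spent reagent (k = 1.00 L mol⁻¹ h⁻¹)
    solid reagent ⇌ coupling partner, rate k4*(cs4 - [coupling partner]) while solid is left; crystals form when [coupling partner] > cs4 (solubility = 0.110 M, k = 2.20 h⁻¹)
    2 coupling partner → self-condensation product (k = 0.110 L mol⁻¹ h⁻¹)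

**Flask and neighbour.** At 2.50 d the flask holds 0% solid reagent, its limiting reagent, and 3.34 × 10⁻⁵ M coupling partner, and the half-life of left-handed substrate by its capture step is 570 d, long against the 2.5 d allowed, with left-handed substrate at 14.8% beside right-handed substrate at 49.3%. In the neighbour flask with 0.062 M of solid reagent, the capture yield of 0.858 gives 0.0532 M captured, left-handed substrate at 41.4% and a reckoned excess of 9.39%. The computed neighbour flask ends with left-handed substrate at 40.9% and a top of 9.85%.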